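All runs are calculated for an exercise.

A turnover was the unit I counted in: one product formed per precatalyst charged, the usual turnover number taken on the catalyst charge. A single-handed catalyst can treat two mirror-image substrates at different rates, so the excess says how far the left-handed product leads in the product.

| flask | left-handed substrate | right-handed substrate | partner | precatalyst | remark | time |
|---|---|---|---|---|---|---|
| autumn | 0.25 M | 0.25 M | 0.075 M (fed, over 25 min) | 11 mM | run made earlier |  |
| summer | 0.25 M | 0.25 M | 0.11 M (fed, over 25 min) | 11 mM | run made earlier |  |
| winter | 0.38 M | 0.38 M | 0.15 M (fed, over 25 min) | 11 mM | run made earlier |  |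
| flask | 0.25 M | 0.25 M | 0.150 M (fed, over 25 min) | 11 mM |  | 15 h |

| run | time / h | left-handed product / % | right-handed product / % | left-handed substrate / % |
|---|---|---|---|---|
| autumn | 1.33 | 2.4 | 0.3 | 47.5 |
| autumn | 4.00 | 2.2 | 1.3 | 47.3 |
| autumn | 8.00 | 2.8 | 0.9 | 48.5 |
| autumn | 10.0 | 2.7 | 0.7 | 47.8 |
| autumn | 15.0 | 1.9 | 1.2 | 47.7 |
| summer | 1.33 | 4.4 | 1.4 | 45.5 |
| summer | 2.50 | 3.9 | 0.9 | 45.9 |
| summer | 4.00 | 3.9 | 1.5 | 45.6 |
| summer | 8.00 | 4.2 | 1.5 | 46.0 |
| summer | 15.0 | 3.8 | 1.3 | 45.4 |
| winter | 3.00 | 5.9 | 2.2 | 44.6 |
| winter | 6.00 | 5.6 | 2.1 | 44.5 |
| winter | 10.0 | 5.2 | 1.8 | 44.5 |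
| winter | 12.0 | 5.8 | 2.1 | 44.9 |
| winter | 15.0 | 5.7 | 1.7 | 44.7 |

(scatter of a reading: 0.3 percentage points)

- excess of left-handed product over right-handed product in the product at 50 min
- excess of left-handed product over right-handed product in the product at 15 h
- part of the left-handed substrate and right-handed substrate charged together that has reacted at 15 h

- free catalyst is single-handed; left-handed substrate and right-handed substrate are mirror images of each other, charged as a racemate, each of them at the stated concentration
- the earlier runs were read with a standard deviation of 0.3 percentage points
- an excess is below zero if the other one leads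

In the earlier runs the readings showed no clear drift from first to last. In the summer run, for example, they ran from 1.33 h to 15.0 h with little change beyond the scatter of 0.3 percentage points, so I let one count stand for a run. The two products together, averaged over the readings of the summer run, came to 5.36% of the substrate charged, which against 11 mM of precatalyst made 2.44 turnovers.

The partner was the limiting reagent by charge in the flask, its 0.150 M being less than the 0.500 M of substrate, so I divided the count by the partner charged. This gave the turnover yield g, turnovers per molar of partner charged, which was 22.1 M⁻¹ in the summer run. The autumn run read 19.9 M⁻¹, a little lower.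

For the flask, with 0.150 M of partner, the summer value of g gave 3.32 turnovers, so I committed to 7.31% reacted.

The forecast gave an excess of 49% at 50 min, an excess of 49% at 15 h and 7.4% reacted, the last slightly above my figure. It held that “reaction stops early, during or soon after dosing”.

The flask gave an excess of 46.3% at 50 min, an excess of 46.2% at 15 h and 9.15% reacted, so the forecast stood within its margins.

    partner + free catalyst + left-handed substrate → free catalyst + left-handed product (k = 5690 M⁻² h⁻¹)
    partner + free catalyst + right-handed substrate → free catalyst + right-handed product (k = 2000 M⁻² h⁻¹)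
    partner → decomposed reagent (k = 2.94 h⁻¹)
    free catalyst → spent catalyst (k = 0.939 h⁻¹)
    partner + precatalyst → free catalyst + spent reagent (k = 4.99 M⁻¹ h⁻¹)

The flask reached 4.16 turnovers, so its g was 27.7 M⁻¹, higher than the summer reading. A neighbouring flask differed from it in one setting, 0.38 M of partner. The flask's g promised 10.5 turnovers there, or 23.2% reacted. The neighbour reacted 32.3%, more than that, with partner at 0% at the end and an excess of 40.6%. It made 14.7 turnovers, a g of 38.7 M⁻¹.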